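## Retrosynthetic overview

Rings: A = methylcyclopentylidene, B = cyclooctene, C = cyclohexane, D = isopropylcyclopentane. The end game from tetracycle 25 is radical removal of a ring-B secondary hydroxyl, hydroxyl-directed hydrogenation of an exocyclic methylidene (this becomes the ring-B methyl) and ester demethylation.
Key disconnection (rings C and B opened together): in ring B, the CH(CH3) carbon, its methyl, its CH2 neighbour and the B/C-fusion CH form an isobutane-1,3-diyl unit. One arm is bonded to the tertiary carbinol carbon and the other to the CH2 beside ring A, so this unit is the retron of a 2-methylidenepropane-1,3-diyl dianion adding to a ketone and an aldehyde. The Z-tetrasubstituted alkene and ring A hold these two carbonyls in a cis-1,5 relationship.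
Precursor 23 is a ring-A/ring-D keto aldehyde carrying a 2-(bromomethyl)allylic bromide, unmasked from bis(allylsilane) 21; 21 comes from addition of a ring-D alkyllithium to ring-A lactone 6.
Ring A (lactone 6): asymmetric conjugate methylation and hydroxymethylation of cyclopentenone, then an intramolecular Horner–Wadsworth–Emmons reaction that fixes the alkene geometry by ring formation. Ring D (17): asymmetric copper hydride reduction to the cis-fused keto lactone 10, convex-face hydrogenation, angular allylation, cross-metathesis.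
Order of ring formation: A and D on separate fragments, then C and B (in that order) in one operation.

Key step: step 15

Assumption (chemistry): 7 and 16 are taken as purchasable, and the ligand antipodes in steps 1 and 4 are chosen to give the configurations shown.

## Route

Step 1
Reactants: 1 cyclopent-2-en-1-one
Product: 3 (2R,3R)-2-(hydroxymethyl)-3-methylcyclopentan-1-one, via silyl enol ether 2 (not isolated)
Conditions: Me2Zn, Cu(OTf)2 (2 mol %), Feringa-type phosphoramidite ligand (antipode giving 3R), toluene, −30 °C; TMSCl; then aq. HCHO, Yb(OTf)3 (10 mol %), THF, rt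
Reagents that add atoms: dimethylzinc C[Zn]C; chlorotrimethylsilane C[Si](C)(C)Cl (silyl group of 2 only); formaldehyde C=O
Why: Cu-catalysed asymmetric conjugate addition sets the methyl-bearing centre under ligand control and gives a regiodefined zinc enolate that is silylated to 2, whose Lewis-acid-catalysed aqueous Mukaiyama hydroxymethylation places the CH2OH group at the carbon between carbonyl and methine with the epimerisable centre settling trans to the methyl group.

Step 2
Reactants: 3 (2R,3R)-2-(hydroxymethyl)-3-methylcyclopentan-1-one; 4 2-(diethoxyphosphoryl)propanoic acid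
Product: 5 [(1R,2R)-2-methyl-5-oxocyclopentyl]methyl 2-(diethoxyphosphoryl)propanoate
Conditions: DCC, DMAP (cat), CH2Cl2, 0 °C
Reagents that add atoms: none
Why: Steglich esterification of the unhindered primary alcohol proceeds at 0 °C, where beta-elimination of the beta-acyloxy ketone is slow, and creates no stereocentre.

Step 3
Reactants: 5 [(1R,2R)-2-methyl-5-oxocyclopentyl]methyl 2-(diethoxyphosphoryl)propanoate
Product: 6 (7R,7aS)-4,7-dimethyl-5,6,7,7a-tetrahydrocyclopenta[c]pyran-3(1H)-one (ring-A lactone)
Conditions: LiCl, DBU, MeCN, rt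
Reagents that add atoms: none
Why: Intramolecular Horner–Wadsworth–Emmons olefination under Masamune–Roush conditions forms the tetrasubstituted alkene inside a six-membered lactone, so the acyl carbon can only end up cis to the ring-A methine that carries the CH2O arm, while the mild base leaves that methine trans to the methyl group.

Step 4
Reactants: 7 methyl 3-oxocyclopent-1-ene-1-carboxylate
Product: 10 (3aS,6aR)-tetrahydro-1H-cyclopenta[c]furan-1,4(3H)-dione (cis-fused keto lactone), via silyl enol ether 8 (not isolated), via hydroxymethyl keto ester 9 (not isolated)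
Conditions: CuCl (5 mol %), NaOtBu (5 mol %), p-Tol-BINAP (5 mol %, antipode giving 1R), PhMe2SiH, toluene, −20 °C; then aq. HCHO, Sc(OTf)3 (10 mol %), THF, rt; then PPTS, toluene, 80 °C
Reagents that add atoms: dimethyl(phenyl)silane C[SiH](C)c1ccccc1 (silyl group of 8 only); formaldehyde C=O
Why: Ligand-controlled copper hydride conjugate reduction delivers hydride to the ester-bearing beta carbon (sets the 1R centre) and gives silyl enol ether 8 regiospecifically, its Mukaiyama hydroxymethylation gives 9, and acid equilibrates the ketone alpha centre so that only the cis isomer lactonises to the cis-fused keto lactone.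

Step 5
Reactants: 10 (3aS,6aR)-tetrahydro-1H-cyclopenta[c]furan-1,4(3H)-dione
Product: 11 (3aS,6aR)-1-oxo-3,3a,6,6a-tetrahydro-1H-cyclopenta[c]furan-4-yl trifluoromethanesulfonate
Conditions: LiN(SiMe3)2, THF, −78 °C; PhNTf2, −78 to 0 °C
Reagents that add atoms: N-phenylbis(trifluoromethanesulfonimide) O=S(=O)(N(c1ccccc1)S(=O)(=O)C(F)(F)F)C(F)(F)F
Why: Kinetic deprotonation by the hindered amide base occurs at the unhindered CH2 alpha to the ketone rather than at the ring-fusion methines, and O-triflation of this enolate gives the less substituted enol triflate without touching the stereocentres.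

Step 6
Reactants: 11 (3aS,6aR)-1-oxo-3,3a,6,6a-tetrahydro-1H-cyclopenta[c]furan-4-yl trifluoromethanesulfonate; 12 4,4,5,5-tetramethyl-2-(prop-1-en-2-yl)-1,3,2-dioxaborolane
Product: 13 (3aR,6aR)-4-(prop-1-en-2-yl)-3,3a,6,6a-tetrahydro-1H-cyclopenta[c]furan-1-one
Conditions: Pd(dppf)Cl2 (5 mol %), K3PO4, THF/H2O, 50 °C
Reagents that add atoms: none
Why: Suzuki–Miyaura coupling of an enol triflate with an alkenylboronate is reliable in the presence of a lactone and installs the three isopropyl carbons.

Step 7
Reactants: 13 (3aR,6aR)-4-(prop-1-en-2-yl)-3,3a,6,6a-tetrahydro-1H-cyclopenta[c]furan-1-one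
Product: 14 (3aS,4R,6aR)-4-(propan-2-yl)hexahydro-1H-cyclopenta[c]furan-1-one
Conditions: H2 (1 atm), Pd/C, EtOAc, rt
Reagents that add atoms: none
Why: Heterogeneous hydrogenation saturates the diene from the convex face of the cis-fused bicyclo[3.3.0] lactone, so hydrogen arrives syn to the two ring-fusion hydrogens and the isopropyl group is pushed to the concave face, cis to the lactone CH2O arm.

Step 8
Reactants: 14 (3aS,4R,6aR)-4-(propan-2-yl)hexahydro-1H-cyclopenta[c]furan-1-one
Product: 15 (3aS,4R,6aS)-4-(propan-2-yl)-6a-(prop-2-en-1-yl)hexahydro-1H-cyclopenta[c]furan-1-one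
Conditions: LiN(iPr)2, THF, −78 °C; allyl bromide, DMPU, −78 to −20 °C
Reagents that add atoms: allyl bromide C=CCBr
Why: Alkylation of the lactone enolate at the ring-fusion carbon can only give the cis-fused product, so allyl bromide adds from the convex face and creates the quaternary centre with the allyl group trans to the CH2O arm and the carbonyl cis to it.

Step 9
Reactants: 15 (3aS,4R,6aS)-4-(propan-2-yl)-6a-(prop-2-en-1-yl)hexahydro-1H-cyclopenta[c]furan-1-one; 16 2-methylidenepropane-1,3-diylbis(trimethylsilane)
Product: 17 (3aS,4R,6aS)-4-(propan-2-yl)-6a-{4-(trimethylsilyl)-3-[(trimethylsilyl)methyl]but-2-en-1-yl}hexahydro-1H-cyclopenta[c]furan-1-one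
Conditions: second-generation Hoveyda–Grubbs catalyst RuCl2(H2IMes)(=CH–C6H4–2-OiPr) (10 mol %), 16 (8 equiv), CH2Cl2, 40 °C
Reagents that add atoms: none
Why: Olefin cross-metathesis of the terminal alkene with an excess of the symmetric 1,1-disubstituted allylsilane alkene gives the trisubstituted alkene, which has no E/Z issue because both new substituents are identical.

Step 10
Reactants: 17 (3aS,4R,6aS)-4-(propan-2-yl)-6a-{4-(trimethylsilyl)-3-[(trimethylsilyl)methyl]but-2-en-1-yl}hexahydro-1H-cyclopenta[c]furan-1-one
Product: 18 (1S,2S,3R)-2-[(phenylsulfanyl)methyl]-3-(propan-2-yl)-1-{4-(trimethylsilyl)-3-[(trimethylsilyl)methyl]but-2-en-1-yl}cyclopentane-1-carboxylic acid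
Conditions: PhSNa, DMF, 120 °C; then 1 M HCl
Reagents that add atoms: sodium benzenethiolate [Na+].[S-]c1ccccc1
Why: The soft thiolate opens the gamma-lactone by SN2 attack at the CH2–O carbon (alkyl–oxygen cleavage) in a dipolar aprotic solvent, which frees the carboxylate and leaves all stereocentres and the allylsilanes untouched.

Step 11
Reactants: 18 (1S,2S,3R)-2-[(phenylsulfanyl)methyl]-3-(propan-2-yl)-1-{4-(trimethylsilyl)-3-[(trimethylsilyl)methyl]but-2-en-1-yl}cyclopentane-1-carboxylic acid; 6 (7R,7aS)-4,7-dimethyl-5,6,7,7a-tetrahydrocyclopenta[c]pyran-3(1H)-one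
Product: 20 (1S,2S,3R)-2-{(Z)-3-[(2S,3R)-2-(hydroxymethyl)-3-methylcyclopentylidene]-2-oxobutyl}-3-(propan-2-yl)-1-{4-(trimethylsilyl)-3-[(trimethylsilyl)methyl]but-2-en-1-yl}cyclopentane-1-carboxylic acid (in equilibrium with its six-membered hemiketal), via dilithio species 19 (not isolated)
Conditions: n-BuLi (1 equiv), THF, −78 °C; Li powder, 4,4′-di-tert-butylbiphenyl (5 mol %), −78 °C; solution cannulated from excess Li onto 6, −78 °C; then 1 M HCl to pH 4
Reagents that add atoms: n-butyllithium [Li]CCCC and lithium [Li] (lithium of 19 only)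
Why: Arene-catalysed reductive lithiation of the alkyl phenyl sulfide, with the acid masked as its lithium carboxylate, gives primary alkyllithium 19, which adds once to the lactone carbonyl because the tetrahedral lithium hemiketal persists at −78 °C, so the alkene geometry fixed in 6 is carried into the enone.

Step 12
Reactants: 20 (hydroxy enone acid)
Product: 21 methyl (1S,2S,3R)-2-{(Z)-3-[(2S,3R)-2-(hydroxymethyl)-3-methylcyclopentylidene]-2-oxobutyl}-3-(propan-2-yl)-1-{4-(trimethylsilyl)-3-[(trimethylsilyl)methyl]but-2-en-1-yl}cyclopentane-1-carboxylate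
Conditions: TMSCHN2, MeOH/toluene, 0 °C
Reagents that add atoms: (trimethylsilyl)diazomethane C[Si](C)(C)C=[N+]=[N-]
Why: Methyl esterification with trimethylsilyldiazomethane is neutral and chemoselective for the carboxylic acid, protecting it against bromolactonisation in the next step.

Step 13
Reactants: 21 (bis(allylsilane) hydroxy enone methyl ester)
Product: 22 methyl (1S,2S,3R)-1-[2-bromo-3-(bromomethyl)but-3-en-1-yl]-2-{(Z)-3-[(2S,3R)-2-(hydroxymethyl)-3-methylcyclopentylidene]-2-oxobutyl}-3-(propan-2-yl)cyclopentane-1-carboxylate (both epimers at the CHBr carbon)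
Conditions: NBS (2.1 equiv), CH2Cl2, −78 to 0 °C, dark
Reagents that add atoms: N-bromosuccinimide O=C1CCC(=O)N1Br
Why: Electrophilic bromodesilylation (SE2′ substitution of allylsilanes) converts each allylsilane arm into an allylic bromide with allylic transposition, while the electron-poor enone alkene is inert to the electrophile.

Step 14
Reactants: 22 (dibromide hydroxy enone)
Product: 23 methyl (1S,2S,3R)-1-[2-bromo-3-(bromomethyl)but-3-en-1-yl]-2-{(Z)-3-[(2S,3R)-2-formyl-3-methylcyclopentylidene]-2-oxobutyl}-3-(propan-2-yl)cyclopentane-1-carboxylate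
Conditions: Dess–Martin periodinane, pyridine, CH2Cl2, 0 °C; used at once
Reagents that add atoms: none
Why: Dess–Martin oxidation converts the primary alcohol of the open hydroxy ketone form into the aldehyde under buffered conditions, the hemiketal form having no carbinol hydrogen, and tolerates the allylic bromides.

Step 15
Reactants: 23 (keto aldehyde dibromide)
Product: 25 tetracyclic diol methyl ester (A–B–C–D skeleton of the target with an exocyclic methylidene in place of the ring-B methyl and a secondary hydroxyl of either configuration on the ring-B carbon beside ring A), via monocyclised bromo aldehyde 24 (not isolated)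
Conditions: In powder (6 equiv), DMF (0.005 M), rt; aq. NH4Cl
Reagents that add atoms: none
Why: Zerovalent indium inserts into the allylic C–Br bonds to give an allylindium reagent whose two termini act in turn as nucleophiles (Barbier-type carbonyl allylation; the closest known reaction type is the indium- or zinc-mediated double allylation with 2-(bromomethyl)allyl bromide as an isobutene 1,3-dianion equivalent, together with metal-mediated intramolecular allylations that close six- and eight-membered carbocycles). The substituted allyl terminus first adds 1,2 to the enone carbonyl and closes ring C through a six-membered carbocyclic chair (6-exo-type closure; every other pairing of terminus and carbonyl would need an 8-, 10- or 12-membered ring), which gives 24. The second C–Br bond is then metallated and either of the two equivalent CH2 termini of the resulting 2-substituted allylindium attacks the aldehyde, closing ring B as an eight-membered ring between two arms that sit gauche on adjacent ring-C carbons and are held close by the Z-alkene on ring A. The B/C-fusion methine is controlled by the trans-fused ring D and its axial ester, because the allyl unit must take the equatorial site of the forming chair and so its hydrogen becomes axial and syn to the ester, and the carbinol centre is controlled by the preference of the bulky alkenyl substituent of the ketone for the equatorial site, which makes oxygen axial and anti to the fusion hydrogen (trans-fused B/C). The step needs ketone-before-aldehyde chemoselectivity (secured by ring size), 1,2- rather than 1,4-addition (allylindium reagents add 1,2 and the beta carbon is fully substituted) and retention of the aldehyde alpha centre (neutral medium, and its trans relation to the ring-A methyl is the thermodynamic one). The configuration of the new secondary alcohol does not matter because step 17 removes it.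

Step 16
Reactants: 25 (tetracyclic diol methyl ester)
Product: 26 O-imidazolylthiocarbonyl derivative of 25 at the ring-B secondary alcohol
Conditions: 1,1′-thiocarbonyldiimidazole, DMAP, ClCH2CH2Cl, 60 °C
Reagents that add atoms: 1,1′-thiocarbonyldiimidazole S=C(n1ccnc1)n1ccnc1
Why: The secondary alcohol is thioacylated selectively because the tertiary allylic alcohol is too hindered to react with thiocarbonyldiimidazole.

Step 17
Reactants: 26 (thiocarbonyl derivative)
Product: 27 tetracyclic methylidene alcohol methyl ester (ring-B CH2 in place of the former CHOH)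
Conditions: Bu3SnH (5 equiv, 0.5 M), AIBN (cat), toluene, 100 °C
Reagents that add atoms: none
Why: Barton–McCombie radical deoxygenation replaces the secondary C–O bond by C–H, a high stannane concentration trapping the homoallylic radical before it can rearrange, and no stereocentre is created.

Step 18
Reactants: 27 (tetracyclic methylidene alcohol methyl ester)
Product: 28 sesterfisheric acid methyl ester
Conditions: H2 (50 bar), [Rh(nbd)(dppb)]BF4 (5 mol %), CH2Cl2, rt
Reagents that add atoms: none
Why: Hydroxyl-directed homogeneous hydrogenation with a cationic rhodium catalyst delivers hydrogen to the exocyclic alkene from the face bound by the homoallylic tertiary alcohol, placing the new hydrogen syn to the hydroxyl group and the methyl group anti to it, while the tetrasubstituted alkene is not reduced.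

Step 19
Reactants: 28 sesterfisheric acid methyl ester
Product: 29 sesterfisheric acid
Conditions: NaSEt, DMF, 80 °C; then dilute HCl to pH 4, 0 °C
Reagents that add atoms: none
Why: Nucleophilic demethylation by thiolate (SN2 at the ester methyl group) cleaves the hindered neopentyl-type methyl ester without acid, so the tertiary allylic alcohol survives.

## Compound list

1 | cyclopent-2-en-1-one | O=C1C=CCC1 | starting material
2 | trimethyl{[(3R)-3-methylcyclopent-1-en-1-yl]oxy}silane | C[C@@H]1CCC(O[Si](C)(C)C)=C1 | intermediate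
3 | (2R,3R)-2-(hydroxymethyl)-3-methylcyclopentan-1-one (trans) | O=C1CC[C@@H](C)[C@@H]1CO | intermediate
4 | 2-(diethoxyphosphoryl)propanoic acid | CC(C(=O)O)P(=O)(OCC)OCC | starting material
5 | [(1R,2R)-2-methyl-5-oxocyclopentyl]methyl 2-(diethoxyphosphoryl)propanoate | O=C1CC[C@@H](C)[C@@H]1COC(=O)C(C)P(=O)(OCC)OCC | intermediate
6 | (7R,7aS)-4,7-dimethyl-5,6,7,7a-tetrahydrocyclopenta[c]pyran-3(1H)-one | CC1=C2CC[C@@H](C)[C@@H]2COC1=O | intermediate
7 | methyl 3-oxocyclopent-1-ene-1-carboxylate | COC(=O)C1=CC(=O)CC1 | starting material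
8 | methyl (1R)-3-{[dimethyl(phenyl)silyl]oxy}cyclopent-2-ene-1-carboxylate | COC(=O)[C@@H]1CCC(O[Si](C)(C)c2ccccc2)=C1 | intermediate
9 | methyl (1R)-2-(hydroxymethyl)-3-oxocyclopentane-1-carboxylate (epimers at C-2) | COC(=O)[C@@H]1CCC(=O)C1CO | intermediate
10 | (3aS,6aR)-tetrahydro-1H-cyclopenta[c]furan-1,4(3H)-dione (cis-fused keto lactone) | O=C1OC[C@H]2C(=O)CC[C@@H]12 | intermediate
11 | (3aS,6aR)-1-oxo-3,3a,6,6a-tetrahydro-1H-cyclopenta[c]furan-4-yl trifluoromethanesulfonate | O=C1OC[C@H]2C(OS(=O)(=O)C(F)(F)F)=CC[C@@H]12 | intermediate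
12 | 4,4,5,5-tetramethyl-2-(prop-1-en-2-yl)-1,3,2-dioxaborolane | CC(=C)B1OC(C)(C)C(C)(C)O1 | starting material
13 | (3aR,6aR)-4-(prop-1-en-2-yl)-3,3a,6,6a-tetrahydro-1H-cyclopenta[c]furan-1-one | O=C1OC[C@H]2C(C(C)=C)=CC[C@@H]12 | intermediate
14 | (3aS,4R,6aR)-4-(propan-2-yl)hexahydro-1H-cyclopenta[c]furan-1-one (isopropyl on the concave face, cis to CH2O) | O=C1OC[C@H]2[C@@H](C(C)C)CC[C@@H]12 | intermediate
15 | (3aS,4R,6aS)-4-(propan-2-yl)-6a-(prop-2-en-1-yl)hexahydro-1H-cyclopenta[c]furan-1-one | C=CC[C@@]12CC[C@H](C(C)C)[C@@H]1COC2=O | intermediate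
16 | 2-methylidenepropane-1,3-diylbis(trimethylsilane) | C=C(C[Si](C)(C)C)C[Si](C)(C)C | starting material
17 | (3aS,4R,6aS)-4-(propan-2-yl)-6a-{4-(trimethylsilyl)-3-[(trimethylsilyl)methyl]but-2-en-1-yl}hexahydro-1H-cyclopenta[c]furan-1-one | C[Si](C)(C)CC(C[Si](C)(C)C)=CC[C@@]12CC[C@H](C(C)C)[C@@H]1COC2=O | intermediate
18 | (1S,2S,3R)-2-[(phenylsulfanyl)methyl]-3-(propan-2-yl)-1-{4-(trimethylsilyl)-3-[(trimethylsilyl)methyl]but-2-en-1-yl}cyclopentane-1-carboxylic acid | C[Si](C)(C)CC(C[Si](C)(C)C)=CC[C@@]1(C(=O)O)CC[C@H](C(C)C)[C@@H]1CSc1ccccc1 | intermediate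
19 | dilithio species from 18 (lithium carboxylate, CH2Li in place of CH2SPh) | C[Si](C)(C)CC(C[Si](C)(C)C)=CC[C@@]1(C(=O)O[Li])CC[C@H](C(C)C)[C@@H]1C[Li] | intermediate
20 | (1S,2S,3R)-2-{(Z)-3-[(2S,3R)-2-(hydroxymethyl)-3-methylcyclopentylidene]-2-oxobutyl}-3-(propan-2-yl)-1-{4-(trimethylsilyl)-3-[(trimethylsilyl)methyl]but-2-en-1-yl}cyclopentane-1-carboxylic acid (open form; acyl carbon cis to the ring-A CH bearing CH2OH) | C[Si](C)(C)CC(C[Si](C)(C)C)=CC[C@@]1(C(=O)O)CC[C@H](C(C)C)[C@@H]1CC(=O)/C(C)=C2/CC[C@@H](C)[C@@H]2CO | intermediate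
21 | methyl ester of 20 | C[Si](C)(C)CC(C[Si](C)(C)C)=CC[C@@]1(C(=O)OC)CC[C@H](C(C)C)[C@@H]1CC(=O)/C(C)=C2/CC[C@@H](C)[C@@H]2CO | intermediate
22 | methyl (1S,2S,3R)-1-[2-bromo-3-(bromomethyl)but-3-en-1-yl]-2-{(Z)-3-[(2S,3R)-2-(hydroxymethyl)-3-methylcyclopentylidene]-2-oxobutyl}-3-(propan-2-yl)cyclopentane-1-carboxylate (CHBr epimers) | C=C(CBr)C(Br)C[C@@]1(C(=O)OC)CC[C@H](C(C)C)[C@@H]1CC(=O)/C(C)=C2/CC[C@@H](C)[C@@H]2CO | intermediate
23 | methyl (1S,2S,3R)-1-[2-bromo-3-(bromomethyl)but-3-en-1-yl]-2-{(Z)-3-[(2S,3R)-2-formyl-3-methylcyclopentylidene]-2-oxobutyl}-3-(propan-2-yl)cyclopentane-1-carboxylate | C=C(CBr)C(Br)C[C@@]1(C(=O)OC)CC[C@H](C(C)C)[C@@H]1CC(=O)/C(C)=C2/CC[C@@H](C)[C@@H]2C=O | intermediate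
24 | monocyclised intermediate: rings C and D formed, axial tertiary alcohol, equatorial 3-bromoprop-1-en-2-yl group on the neighbouring carbon, free aldehyde on ring A | BrCC(=C)[C@H]1C[C@@]2(C(=O)OC)CC[C@H](C(C)C)[C@@H]2C[C@]1(O)/C(C)=C3/CC[C@@H](C)[C@@H]3C=O | intermediate
25 | tetracyclic diol methyl ester (exocyclic methylidene on ring B; ring-B secondary alcohol of either configuration; other centres as in the target) | C/C1=C2\CC[C@@H](C)[C@@H]2C(O)CC(=C)[C@H]2C[C@@]3(C(=O)OC)CC[C@H](C(C)C)[C@@H]3C[C@]12O | intermediate
26 | O-(1H-imidazol-1-ylcarbonothioyl) derivative of 25 at the secondary alcohol | C/C1=C2\CC[C@@H](C)[C@@H]2C(OC(=S)n4ccnc4)CC(=C)[C@H]2C[C@@]3(C(=O)OC)CC[C@H](C(C)C)[C@@H]3C[C@]12O | intermediate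
27 | tetracyclic methylidene alcohol methyl ester (deoxygenated 25) | C/C1=C2\CC[C@@H](C)[C@@H]2CCC(=C)[C@H]2C[C@@]3(C(=O)OC)CC[C@H](C(C)C)[C@@H]3C[C@]12O | intermediate
28 | sesterfisheric acid methyl ester | C/C1=C2\CC[C@@H](C)[C@@H]2CC[C@H](C)[C@H]2C[C@@]3(C(=O)OC)CC[C@H](C(C)C)[C@@H]3C[C@]12O | intermediate
29 | sesterfisheric acid | C/C1=C2\CC[C@@H](C)[C@@H]2CC[C@H](C)[C@H]2C[C@@]3(C(=O)O)CC[C@H](C(C)C)[C@@H]3C[C@]12O | target

## Step count and risks

Total step count: 19. Longest linear sequence: 16 steps (steps 4 to 19); the ring-A branch (steps 1 to 3) joins at step 11.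

Steps most likely to fail:

1. Step 15. What may go wrong: addition of the allylindium to the wrong face of the ketone (alkenyl group axial), or protonolysis of the second allylindium before the slow eight-membered ring closure. The fallback sets out from 21, before the silicon is exchanged for bromine. Dess–Martin oxidation (pyridine, CH2Cl2, 0 °C) gives the bis(allylsilane) keto aldehyde F1. TiCl4 (CH2Cl2, −78 °C, high dilution) then carries out a tandem Hosomi–Sakurai double allylation through open transition states, first at the ketone (ring C) and then at the aldehyde (ring B). This comes back to the route at 25.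

2. Step 11. What may go wrong: gamma-deprotonation of lactone 6 by the strongly basic alkyllithium (with epimerisation of the ring-A methine), or incomplete reductive cleavage of the C–S bond. The fallback sets out from 18 and uses a stabilised sulfonyl carbanion instead. Esterification (MeI, K2CO3, DMF) gives the methyl ester sulfide F2. Oxidation (H2O2, (NH4)6Mo7O24 cat, EtOH) gives the sulfone F3. Its lithium carbanion (LiN(SiMe3)2, 2 equiv, THF, −78 °C) is acylated by lactone 6 to the beta-keto sulfone F4. Reductive desulfonylation with Al(Hg) in aqueous THF comes back to the route at 21.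

3. Step 9. What may go wrong: the crowded 1,1-disubstituted alkene 16 does not enter the metathesis cycle, so that only homodimerisation of 15 occurs. The fallback sets out from 15. Ozonolysis (O3, CH2Cl2, −78 °C, then Me2S) gives the aldehyde F5. Dibromo-olefination (CBr4, PPh3, CH2Cl2, 0 °C) gives the 1,1-dibromoalkene F6. A double Negishi coupling with Me3SiCH2ZnBr (Pd(PtBu3)2 cat, THF) installs both CH2SiMe3 groups and comes back to the route at 17.

Further compounds
F1 | step 15 | methyl (1S,2S,3R)-2-{(Z)-3-[(2S,3R)-2-formyl-3-methylcyclopentylidene]-2-oxobutyl}-3-(propan-2-yl)-1-{4-(trimethylsilyl)-3-[(trimethylsilyl)methyl]but-2-en-1-yl}cyclopentane-1-carboxylate | C[Si](C)(C)CC(C[Si](C)(C)C)=CC[C@@]1(C(=O)OC)CC[C@H](C(C)C)[C@@H]1CC(=O)/C(C)=C2/CC[C@@H](C)[C@@H]2C=O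
F2 | step 11 | methyl (1S,2S,3R)-2-[(phenylsulfanyl)methyl]-3-(propan-2-yl)-1-{4-(trimethylsilyl)-3-[(trimethylsilyl)methyl]but-2-en-1-yl}cyclopentane-1-carboxylate | C[Si](C)(C)CC(C[Si](C)(C)C)=CC[C@@]1(C(=O)OC)CC[C@H](C(C)C)[C@@H]1CSc1ccccc1
F3 | step 11 | methyl (1S,2S,3R)-2-[(benzenesulfonyl)methyl]-3-(propan-2-yl)-1-{4-(trimethylsilyl)-3-[(trimethylsilyl)methyl]but-2-en-1-yl}cyclopentane-1-carboxylate | C[Si](C)(C)CC(C[Si](C)(C)C)=CC[C@@]1(C(=O)OC)CC[C@H](C(C)C)[C@@H]1CS(=O)(=O)c1ccccc1
F4 | step 11 | beta-keto sulfone: 21 carrying a benzenesulfonyl group on the CH2 between ring D and the ketone (both epimers) | C[Si](C)(C)CC(C[Si](C)(C)C)=CC[C@@]1(C(=O)OC)CC[C@H](C(C)C)[C@@H]1C(S(=O)(=O)c1ccccc1)C(=O)/C(C)=C2/CC[C@@H](C)[C@@H]2CO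
F5 | step 9 | 2-[(3aS,4R,6aS)-1-oxo-4-(propan-2-yl)hexahydro-1H-cyclopenta[c]furan-6a-yl]acetaldehyde | O=CC[C@@]12CC[C@H](C(C)C)[C@@H]1COC2=O
F6 | step 9 | (3aS,4R,6aS)-6a-(3,3-dibromoprop-2-en-1-yl)-4-(propan-2-yl)hexahydro-1H-cyclopenta[c]furan-1-one | BrC(Br)=CC[C@@]12CC[C@H](C(C)C)[C@@H]1COC2=O
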